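**Plan**

1. Retrosynthesis (germacrane numbering: ring C1–C10, C11–C13 on C7, C14 on C10, C15 on C4): the two oxiranes and the two acyl groups (O8 acrylate, O13 acetate) are removed first, then the ten-membered ring is cut at C9–C10, the butenolide at C6–C7 together with its C6–O lactone bond, and C7–C11 by an aldol disconnection.
2. Enabling feature: C8(O)–C9H2 is the β,α-unit of a β-hydroxy acid, so L-malate maps onto C7–C8–C9 plus a carboxyl that can leave as CO2 to give a C9 radical. C10 is the methyl-bearing carbon of the E C1=C10 olefin, hence an E alkenyl bromide. The butenolide ring (O, C12, C11, C7, C6) is in place before the carbocycle closes.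
3. Forward: geranyl acetate gives an E,E bromodienal (C1–C6, C10, C14, C15) and dimethyl L-malate gives a Z enol triflate (C7–C9, C11–C13, extra carboxyl). The chain is joined at C6–C7 with closure of the lactone ring, the ten-membered ring closes at C9–C10, and both oxiranes are made in the last step.
4. Stereochemistry: C8 comes from L-malic acid, C6 from a ligand-controlled Nozaki–Hiyama–Kishi addition, the E olefins from geranyl acetate and a syn hydrozirconation, and C1, C10, C4, C5 from attack on the outer faces of the E,E-cyclodecadiene.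

Key step: step 16

Remark: the (S)-oxazoline–sulfonamide ligand of step 13 (a reagent, two known steps from 2-aminobenzonitrile and (S)-valinol) is assumed to give the 6R carbinol; if the sense is opposite, its enantiomer is used and nothing else changes. TBS = tert-butyldimethylsilyl, PMB = 4-methoxybenzyl.

**Route**

Step 1
Reactants: 1 geranyl acetate
Product: 2 6,7-epoxygeranyl acetate (racemic)
Conditions: mCPBA (1.0 equiv), NaHCO3, CH2Cl2, 0 °C
Reagents that add atoms: 3-chloroperoxybenzoic acid, OOC(=O)c1cccc(Cl)c1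
Why: Prilezhaev epoxidation should take the more electron-rich 6,7-olefin and spare the olefin deactivated by the allylic acetate; the oxirane carbon is racemic and is destroyed in step 2.

Step 2
Reactants: 2 6,7-epoxygeranyl acetate
Product: 4 (2E)-3-methyl-6-oxohex-2-en-1-yl acetate, via glycol 3 (not isolated)
Conditions: HIO4·2H2O, THF/H2O, 0 °C
Reagents that add atoms: none
Why: Periodic acid should hydrolyse the oxirane to the glycol and cleave it in the same flask (Malaprade glycol cleavage), leaving the aldehyde carbon that becomes C1 without touching the acetate or the E olefin.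

Step 3
Reactants: 4 (2E)-3-methyl-6-oxohex-2-en-1-yl acetate
Product: 5 (2E)-3-methylhept-2-en-6-yn-1-ol
Conditions: dimethyl (1-diazo-2-oxopropyl)phosphonate, K2CO3, MeOH, 0 °C to rt
Reagents that add atoms: dimethyl (1-diazo-2-oxopropyl)phosphonate, CC(=O)C(=[N+]=[N-])P(=O)(OC)OC
Why: Ohira–Bestmann homologation turns the aldehyde into the terminal alkyne (new carbon = C10), and the K2CO3/MeOH medium should methanolyse the acetate in the same operation; no stereocentre is formed.

Step 4
Reactants: 5 (2E)-3-methylhept-2-en-6-yn-1-ol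
Product: 7 (2E)-3-methyloct-2-en-6-yn-1-ol, via dilithio alkynolate 6 (not isolated)
Conditions: n-BuLi (2.1 equiv), THF, −78 to −20 °C; MeI (1.05 equiv), −78 °C to rt; aq. NH4Cl
Reagents that add atoms: iodomethane, CI
Why: Alkylation of the lithium acetylide of the dianion with iodomethane should install C14 on carbon, because the lithium alkoxide is a poor nucleophile in THF at low temperature.

Step 5
Reactants: 7 (2E)-3-methyloct-2-en-6-yn-1-ol
Product: 9 (2E,6E)-7-bromo-3-methylocta-2,6-dien-1-ol, via alkenylzirconocene 8 (not isolated)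
Conditions: Cp2Zr(H)Cl (3 equiv), THF, rt then 45 °C; N-bromosuccinimide (1.05 equiv), 0 °C
Reagents that add atoms: N-bromosuccinimide, O=C1CCC(=O)N1Br
Why: syn-Hydrozirconation puts zirconium on the less hindered, methyl-bearing alkyne carbon after equilibration with excess hydride, and bromodezirconation with retention should give the E alkenyl bromide; the first equivalent of hydride is consumed by the hydroxyl.

Step 6
Reactants: 9 (2E,6E)-7-bromo-3-methylocta-2,6-dien-1-ol
Product: 10 (2E,6E)-7-bromo-3-methylocta-2,6-dienal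
Conditions: MnO2 (excess), CH2Cl2, rt
Reagents that add atoms: none
Why: MnO2 oxidation of the primary allylic alcohol should give the enal (C6 aldehyde) without isomerising the 2E olefin or touching the alkenyl bromide.

Step 7
Reactants: 11 dimethyl L-malate
Product: 12 dimethyl (2S)-2-[(tert-butyldimethylsilyl)oxy]butanedioate
Conditions: TBSCl, imidazole, DMF, rt
Reagents that add atoms: tert-butyl(chloro)dimethylsilane, CC(C)(C)[Si](C)(C)Cl
Why: Imidazole-mediated silylation of the secondary hydroxyl; the stereocentre that becomes C8 comes from L-malic acid and is not touched.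

Step 8
Reactants: 12 dimethyl (2S)-2-[(TBS)oxy]butanedioate
Product: 13 methyl (3S)-3-[(TBS)oxy]-4-oxobutanoate
Conditions: iBu2AlH (1.05 equiv), CH2Cl2, −78 °C; aq. potassium sodium tartrate
Reagents that add atoms: none
Why: Partial reduction with iBu2AlH at −78 °C should stop at the aluminium hemiacetal of the more electrophilic α-silyloxy ester, so only C7 reaches the aldehyde level and C8 is not epimerised.

Step 9
Reactants: 14 4-methoxybenzyl alcohol; 15 methyl acrylate
Product: 16 methyl 3-[(4-methoxybenzyl)oxy]propanoate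
Conditions: NaH (5 mol %), THF, 0 °C to rt
Reagents that add atoms: none
Why: Base-catalysed oxa-Michael addition of the benzylic alkoxide to the acrylate gives the C11–C13 unit with O13 already protected.

Step 10
Reactants: 16 methyl 3-[(PMB)oxy]propanoate; 13 methyl (3S)-3-[(TBS)oxy]-4-oxobutanoate
Product: 18 dimethyl (4S)-4-[(TBS)oxy]-3-hydroxy-2-{[(PMB)oxy]methyl}hexanedioate (mixture at C2 and C3), via lithium enolate 17 (not isolated)
Conditions: LiN(iPr)2, THF, −78 °C; then 13, −78 °C; aq. NH4Cl at −78 °C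
Reagents that add atoms: none
Why: Aldol addition of the lithium ester enolate, kept at −78 °C to suppress β-elimination of the alkoxide, forms C7–C11; the two new centres need no control because both carbons become sp2 in steps 11 and 12.

Step 11
Reactants: 18 aldol adduct
Product: 19 dimethyl (4S)-4-[(TBS)oxy]-2-{[(PMB)oxy]methyl}-3-oxohexanedioate
Conditions: Dess–Martin periodinane, NaHCO3, CH2Cl2, rt
Reagents that add atoms: none
Why: Dess–Martin oxidation of the secondary alcohol gives the β-keto ester under buffered, non-basic conditions that leave C8 and the silyl ether intact.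

Step 12
Reactants: 19 β-keto ester
Product: 21 dimethyl (2Z,4S)-4-[(TBS)oxy]-2-{[(PMB)oxy]methyl}-3-{[(trifluoromethyl)sulfonyl]oxy}hex-2-enedioate, via lithium enolate 20 (not isolated)
Conditions: LiN(SiMe3)2 (1.05 equiv), THF, −78 °C; N-(5-chloropyridin-2-yl)bis(trifluoromethanesulfonimide), −78 to 0 °C; aq. NH4Cl
Reagents that add atoms: N-(5-chloropyridin-2-yl)bis(trifluoromethanesulfonimide), FC(F)(F)S(=O)(=O)N(c1ccc(Cl)cn1)S(=O)(=O)C(F)(F)F
Why: O-Sulfonylation of the lithium-chelated enolate, formed at the most acidic carbon C11, should give the Z enol triflate with the triflate cis to the C12 ester, as lactonisation in step 13 requires.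

Step 13
Reactants: 21 Z enol triflate; 10 (2E,6E)-7-bromo-3-methylocta-2,6-dienal
Product: 23 methyl (3S)-3-[(TBS)oxy]-3-[(2R)-2-[(1E,5E)-6-bromo-2-methylhepta-1,5-dien-1-yl]-4-{[(PMB)oxy]methyl}-5-oxo-2,5-dihydrofuran-3-yl]propanoate, via hydroxy diester 22 (not isolated)
Conditions: CrCl2 (3.5 equiv), (S)-4-isopropyl-2-[2-(methanesulfonamido)phenyl]-4,5-dihydrooxazole (3.8 equiv), Et3N (3.8 equiv), NiCl2 (2 mol %), THF, rt; then PPTS, CH2Cl2, rt
Reagents that add atoms: none
Why: Nozaki–Hiyama–Kishi coupling: zerovalent nickel should insert into the activated C7–OTf bond faster than into the hindered C10–Br bond, transmetalation to chromium and ligand-controlled addition to one face of the aldehyde set C6 (6R), and the γ-hydroxy ester with the carbinol cis to the C12 ester lactonises to the butenolide.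

Step 14
Reactants: 23 butenolide methyl ester
Product: 24 (3S)-3-[(TBS)oxy]-3-[(2R)-2-[(1E,5E)-6-bromo-2-methylhepta-1,5-dien-1-yl]-4-{[(PMB)oxy]methyl}-5-oxo-2,5-dihydrofuran-3-yl]propanoic acid
Conditions: Me3SnOH (6 equiv), 1,2-dichloroethane, 70 °C; cold 0.5 M HCl work-up
Reagents that add atoms: trimethyltin hydroxide, C[Sn](C)(C)O
Why: Me3SnOH hydrolysis of the unhindered methyl ester under near-neutral conditions should avoid β-elimination of the silyloxy group and epimerisation at C6; any opened butenolide recloses on acidification.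

Step 15
Reactants: 24 seco acid; 25 N-hydroxyphthalimide
Product: 26 1,3-dioxoisoindolin-2-yl (3S)-3-[(TBS)oxy]-3-[(2R)-2-[(1E,5E)-6-bromo-2-methylhepta-1,5-dien-1-yl]-4-{[(PMB)oxy]methyl}-5-oxo-2,5-dihydrofuran-3-yl]propanoate
Conditions: N,N'-diisopropylcarbodiimide, DMAP (5 mol %), CH2Cl2, 0 °C to rt
Reagents that add atoms: none
Why: Carbodiimide (Steglich-type) esterification of the acid with N-hydroxyphthalimide gives the redox-active ester without touching C6 or C8.

Step 16
Reactants: 26 seco N-acyloxyphthalimide with E alkenyl bromide at C10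
Product: 27 (6R,8S)-8-[(TBS)oxy]-13-[(PMB)oxy]germacra-1(10)E,4E,7(11)-trien-12,6-olide
Conditions: undivided cell, Mg anode, reticulated vitreous carbon cathode, NiCl2·dme (20 mol %), 2,2'-bipyridine (22 mol %), AgNO3 (0.3 equiv), LiCl (0.1 M), DMF, rt, constant current; 26 added by syringe pump to a final 2 mM
Reagents that add atoms: none
Why: Proposed new method: cathodically formed zerovalent nickel–bipyridine inserts into the C10–Br bond, single-electron reduction of the N-acyloxyphthalimide releases CO2 and phthalimide to leave the primary C9 radical, this radical is captured by the alkenylnickel centre of the same molecule, and reductive elimination from trivalent nickel forms C9–C10. The closest known reaction is the intermolecular nickel-electrocatalytic decarboxylative alkenylation of redox-active esters with alkenyl bromides; its ten-membered intramolecular version is not known. The carbocycle closes by radical capture at the metal followed by C(sp3)–C(sp2) reductive elimination, not by radical addition to an olefin. No stereocentre is formed: C6 and C8 are carried in, and the E geometry of C1=C10 should be retained because the alkenylnickel keeps its configuration. The step needs ring closure to win over reduction or dimerisation of the C9 radical, 1,5-hydrogen transfer from C13 and nickel insertion into the allylic lactone C6–O bond; slow addition at high dilution, a high nickel loading, the much faster insertion into C–Br, and a chain pre-bent by two E olefins and the planar butenolide are meant to secure this.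

Step 17
Reactants: 27 macrocyclic silyl ether
Product: 28 (6R,8S)-8-hydroxy-13-[(PMB)oxy]germacra-1(10)E,4E,7(11)-trien-12,6-olide
Conditions: HF·pyridine, pyridine, THF, 0 °C to rt
Reagents that add atoms: none
Why: Fluoride-mediated cleavage of the secondary silyl ether under pyridine-buffered conditions should spare the acid-sensitive cyclodecadiene and the benzyl ether.

Step 18
Reactants: 29 ethyl 2-(hydroxymethyl)acrylate
Product: 30 ethyl 2-{[(TBS)oxy]methyl}acrylate
Conditions: TBSCl, imidazole, CH2Cl2, rt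
Reagents that add atoms: tert-butyl(chloro)dimethylsilane, CC(C)(C)[Si](C)(C)Cl
Why: Imidazole-mediated silylation of the primary allylic alcohol protects the side-chain hydroxyl.

Step 19
Reactants: 30 ethyl 2-{[(TBS)oxy]methyl}acrylate
Product: 31 2-{[(TBS)oxy]methyl}acrylic acid
Conditions: LiOH, THF/H2O, 0 °C; 1 M HCl to pH 4
Reagents that add atoms: lithium hydroxide, [Li+].[OH-]
Why: Saponification of the ethyl ester; the primary silyl ether should survive cold LiOH and the brief mild acidification.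

Step 20
Reactants: 28 C8 alcohol; 31 2-{[(TBS)oxy]methyl}acrylic acid
Product: 32 (6R,8S)-8-(2-{[(TBS)oxy]methyl}acryloyloxy)-13-[(PMB)oxy]germacra-1(10)E,4E,7(11)-trien-12,6-olide
Conditions: N,N'-dicyclohexylcarbodiimide, DMAP (0.2 equiv), CH2Cl2, 0 °C to rt
Reagents that add atoms: none
Why: Steglich esterification acylates O8 without breaking the C8–O bond, so the 8S configuration is retained.

Step 21
Reactants: 32 C8 ester
Product: 33 (6R,8S)-8-(2-{[(TBS)oxy]methyl}acryloyloxy)-13-hydroxygermacra-1(10)E,4E,7(11)-trien-12,6-olide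
Conditions: DDQ, CH2Cl2/pH 7 phosphate buffer, 0 °C
Reagents that add atoms: none
Why: Oxidative cleavage of the 4-methoxybenzyl ether by DDQ proceeds through the benzylic oxocarbenium ion, and buffered conditions should spare the silyl ether and the ring olefins.

Step 22
Reactants: 33 C13 alcohol
Product: 34 (6R,8S)-13-acetoxy-8-(2-{[(TBS)oxy]methyl}acryloyloxy)germacra-1(10)E,4E,7(11)-trien-12,6-olide
Conditions: Ac2O, pyridine, DMAP (5 mol %), CH2Cl2, 0 °C
Reagents that add atoms: acetic anhydride, CC(=O)OC(C)=O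
Why: Acetylation of the primary allylic alcohol installs the C13 acetate after the reductive nickel step, which it would not have survived.

Step 23
Reactants: 34 C13 acetate
Product: 35 (6R,8S)-13-acetoxy-8-[2-(hydroxymethyl)acryloyloxy]germacra-1(10)E,4E,7(11)-trien-12,6-olide
Conditions: HF·pyridine, pyridine, THF, 0 °C
Reagents that add atoms: none
Why: Fluoride-mediated cleavage of the primary silyl ether; both esters, the acetate and the diene should be stable to buffered HF·pyridine.

Step 24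
Reactants: 35 diene diester
Product: 36 target, (1R,4R,5R,6S,8S,10R)-13-acetoxy-1,10:4,5-diepoxy-8-[2-(hydroxymethyl)acryloyloxy]germacr-7(11)-en-12,6-olide
Conditions: dimethyldioxirane (2.5 equiv), acetone/CH2Cl2, −20 to 0 °C
Reagents that add atoms: dimethyldioxirane, CC1(C)OO1
Why: Epoxidation with dimethyldioxirane under neutral conditions should take only the two electron-rich trisubstituted ring olefins (the butenolide and acrylate olefins are electron-poor), each from its outer face in the crown conformer with both methyls syn, which sets 1R,10R and 4R,5R (1β,10α and 4α,5β oxiranes) as in related germacranolides.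

**Compound list**

1 | geranyl acetate, (2E)-3,7-dimethylocta-2,6-dien-1-yl acetate | CC(C)=CCC/C(C)=C/COC(C)=O | starting material
2 | 6,7-epoxygeranyl acetate, racemic | CC1(C)OC1CC/C(C)=C/COC(C)=O | intermediate
3 | (2E)-6,7-dihydroxy-3,7-dimethyloct-2-en-1-yl acetate, racemic glycol | CC(C)(O)C(O)CC/C(C)=C/COC(C)=O | intermediate
4 | (2E)-3-methyl-6-oxohex-2-en-1-yl acetate | O=CCC/C(C)=C/COC(C)=O | intermediate
5 | (2E)-3-methylhept-2-en-6-yn-1-ol | C#CCC/C(C)=C/CO | intermediate
6 | dilithium salt of 5 (lithium alkoxide, lithium acetylide) | [Li]C#CCC/C(C)=C/CO[Li] | intermediate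
7 | (2E)-3-methyloct-2-en-6-yn-1-ol | CC#CCC/C(C)=C/CO | intermediate
8 | E alkenylzirconocene chloride of 7, zirconium on the methyl-bearing carbon (C10) and on the alkoxide oxygen | C/C(=C\CC/C(C)=C/CO[Zr](Cl)(C1C=CC=C1)C1C=CC=C1)[Zr](Cl)(C1C=CC=C1)C1C=CC=C1 | intermediate
9 | (2E,6E)-7-bromo-3-methylocta-2,6-dien-1-ol | Br/C(C)=C/CC/C(C)=C/CO | intermediate
10 | (2E,6E)-7-bromo-3-methylocta-2,6-dienal | Br/C(C)=C/CC/C(C)=C/C=O | intermediate
11 | dimethyl L-malate, dimethyl (2S)-2-hydroxybutanedioate | COC(=O)C[C@H](O)C(=O)OC | starting material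
12 | dimethyl (2S)-2-[(tert-butyldimethylsilyl)oxy]butanedioate | COC(=O)C[C@H](O[Si](C)(C)C(C)(C)C)C(=O)OC | intermediate
13 | methyl (3S)-3-[(tert-butyldimethylsilyl)oxy]-4-oxobutanoate | COC(=O)C[C@H](O[Si](C)(C)C(C)(C)C)C=O | intermediate
14 | 4-methoxybenzyl alcohol | COc1ccc(CO)cc1 | starting material
15 | methyl acrylate | C=CC(=O)OC | starting material
16 | methyl 3-[(4-methoxybenzyl)oxy]propanoate | COC(=O)CCOCc1ccc(OC)cc1 | intermediate
17 | lithium enolate of 16 | COC(O[Li])=CCOCc1ccc(OC)cc1 | intermediate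
18 | dimethyl (4S)-4-[(TBS)oxy]-3-hydroxy-2-{[(PMB)oxy]methyl}hexanedioate, mixture at C2 and C3 | COC(=O)C(COCc1ccc(OC)cc1)C(O)[C@@H](O[Si](C)(C)C(C)(C)C)CC(=O)OC | intermediate
19 | dimethyl (4S)-4-[(TBS)oxy]-2-{[(PMB)oxy]methyl}-3-oxohexanedioate, mixture at C2 | COC(=O)C(COCc1ccc(OC)cc1)C(=O)[C@@H](O[Si](C)(C)C(C)(C)C)CC(=O)OC | intermediate
20 | lithium (Z)-enolate of 19 | COC(=O)/C(COCc1ccc(OC)cc1)=C(\O[Li])[C@@H](O[Si](C)(C)C(C)(C)C)CC(=O)OC | intermediate
21 | dimethyl (2Z,4S)-4-[(TBS)oxy]-2-{[(PMB)oxy]methyl}-3-{[(trifluoromethyl)sulfonyl]oxy}hex-2-enedioate | COC(=O)/C(COCc1ccc(OC)cc1)=C(\OS(=O)(=O)C(F)(F)F)[C@@H](O[Si](C)(C)C(C)(C)C)CC(=O)OC | intermediate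
22 | dimethyl (2E,4S)-3-[(1R,2E,6E)-7-bromo-1-hydroxy-3-methylocta-2,6-dien-1-yl]-4-[(TBS)oxy]-2-{[(PMB)oxy]methyl}hex-2-enedioate, carbinol carbon cis to the C12 ester | Br/C(C)=C/CC/C(C)=C/[C@@H](O)/C(=C(/COCc1ccc(OC)cc1)C(=O)OC)[C@@H](O[Si](C)(C)C(C)(C)C)CC(=O)OC | intermediate
23 | methyl (3S)-3-[(TBS)oxy]-3-[(2R)-2-[(1E,5E)-6-bromo-2-methylhepta-1,5-dien-1-yl]-4-{[(PMB)oxy]methyl}-5-oxo-2,5-dihydrofuran-3-yl]propanoate | Br/C(C)=C/CC/C(C)=C/[C@H]1OC(=O)C(COCc2ccc(OC)cc2)=C1[C@@H](O[Si](C)(C)C(C)(C)C)CC(=O)OC | intermediate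
24 | (3S)-3-[(TBS)oxy]-3-[(2R)-2-[(1E,5E)-6-bromo-2-methylhepta-1,5-dien-1-yl]-4-{[(PMB)oxy]methyl}-5-oxo-2,5-dihydrofuran-3-yl]propanoic acid | Br/C(C)=C/CC/C(C)=C/[C@H]1OC(=O)C(COCc2ccc(OC)cc2)=C1[C@@H](O[Si](C)(C)C(C)(C)C)CC(=O)O | intermediate
25 | N-hydroxyphthalimide | O=C1c2ccccc2C(=O)N1O | starting material
26 | 1,3-dioxoisoindolin-2-yl ester of 24 (seco N-acyloxyphthalimide, E alkenyl bromide at C10, 6R,8S) | Br/C(C)=C/CC/C(C)=C/[C@H]1OC(=O)C(COCc2ccc(OC)cc2)=C1[C@@H](O[Si](C)(C)C(C)(C)C)CC(=O)ON1C(=O)c2ccccc2C1=O | intermediate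
27 | (6R,8S)-8-[(TBS)oxy]-13-[(PMB)oxy]germacra-1(10)E,4E,7(11)-trien-12,6-olide | CC(C)(C)[Si](C)(C)O[C@H]1C/C(C)=C/CC/C(C)=C/[C@H]2OC(=O)C(COCc3ccc(OC)cc3)=C12 | intermediate
28 | (6R,8S)-8-hydroxy-13-[(PMB)oxy]germacra-1(10)E,4E,7(11)-trien-12,6-olide | O[C@H]1C/C(C)=C/CC/C(C)=C/[C@H]2OC(=O)C(COCc3ccc(OC)cc3)=C12 | intermediate
29 | ethyl 2-(hydroxymethyl)acrylate | C=C(CO)C(=O)OCC | starting material
30 | ethyl 2-{[(TBS)oxy]methyl}acrylate | C=C(CO[Si](C)(C)C(C)(C)C)C(=O)OCC | intermediate
31 | 2-{[(TBS)oxy]methyl}acrylic acid | C=C(CO[Si](C)(C)C(C)(C)C)C(=O)O | intermediate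
32 | (6R,8S)-8-(2-{[(TBS)oxy]methyl}acryloyloxy)-13-[(PMB)oxy]germacra-1(10)E,4E,7(11)-trien-12,6-olide | C=C(CO[Si](C)(C)C(C)(C)C)C(=O)O[C@H]1C/C(C)=C/CC/C(C)=C/[C@H]2OC(=O)C(COCc3ccc(OC)cc3)=C12 | intermediate
33 | (6R,8S)-8-(2-{[(TBS)oxy]methyl}acryloyloxy)-13-hydroxygermacra-1(10)E,4E,7(11)-trien-12,6-olide | C=C(CO[Si](C)(C)C(C)(C)C)C(=O)O[C@H]1C/C(C)=C/CC/C(C)=C/[C@H]2OC(=O)C(CO)=C12 | intermediate
34 | (6R,8S)-13-acetoxy-8-(2-{[(TBS)oxy]methyl}acryloyloxy)germacra-1(10)E,4E,7(11)-trien-12,6-olide | C=C(CO[Si](C)(C)C(C)(C)C)C(=O)O[C@H]1C/C(C)=C/CC/C(C)=C/[C@H]2OC(=O)C(COC(C)=O)=C12 | intermediate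
35 | (6R,8S)-13-acetoxy-8-[2-(hydroxymethyl)acryloyloxy]germacra-1(10)E,4E,7(11)-trien-12,6-olide | C=C(CO)C(=O)O[C@H]1C/C(C)=C/CC/C(C)=C/[C@H]2OC(=O)C(COC(C)=O)=C12 | intermediate
36 | (1R,4R,5R,6S,8S,10R)-13-acetoxy-1,10:4,5-diepoxy-8-[2-(hydroxymethyl)acryloyloxy]germacr-7(11)-en-12,6-olide (1β,10α:4α,5β-diepoxide, 6α-O, 8α-O) | C=C(CO)C(=O)O[C@H]1C[C@@]2(C)O[C@@H]2CC[C@@]2(C)O[C@@H]2[C@H]2OC(=O)C(COC(C)=O)=C12 | target

**Count**

Total step count: 24. Longest linear sequence: 16 steps (steps 1–6, 13–17, 20–24).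

**Steps most likely to fail**

Step 16. The C9 radical may be reduced, dimerise or take a hydrogen from C13 by 1,5-transfer before the alkenylnickel of the same molecule captures it, or zerovalent nickel may ionise the allylic lactone C6–O bond; the result would be open-chain or oligomeric material instead of the ten-membered ring. The fallback uses known chemistry only: C9–C10 is made between two molecules by the established nickel-electrocatalytic decarboxylative alkenylation, and the ring is closed at C6–C7 by an intramolecular Nozaki–Hiyama–Kishi reaction. It sets out from 13 and 9 and comes back to the route at 27. Aldehyde 13 is masked with HC(OMe)3 and PPTS in MeOH as dimethyl acetal F1, Me3SnOH gives acid F2, and 25 with N,N'-diisopropylcarbodiimide gives N-acyloxyphthalimide F3. Electrolysis of F3 with bromo dienol 9 (NiCl2·dme, 2,2'-bipyridine, AgNO3, Mg anode, DMF) should give the C9–C10-linked dienol acetal F4, and wet acetone with PPTS frees hydroxy aldehyde F5. Addition of enolate 17 (2.2 equiv, −78 °C) gives diol ester F6, Dess–Martin periodinane oxidises both hydroxyls to keto ester enal F7, and LiN(SiMe3)2 with the pyridyl triflimide gives Z enol triflate enal F8. CrCl2 and catalytic NiCl2 with the sulfonamide ligand of step 13, at 2 mM in THF, then join C7 to the C6 aldehyde, and lactonisation delivers 27.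

Step 13. Insertion into the tetrasubstituted triflate may be slow, facial selectivity at the aldehyde may be poor, or nickel may also activate the C10–Br bond, so that the butenolide forms as a C6 mixture or in low conversion. The fallback sets C6 by reduction instead of addition; it sets out from 21 and 10 and comes back at 23. Triflate 21 is converted with Me3SnSnMe3 and Pd(PPh3)4 (LiCl, THF, 60 °C) into Z alkenylstannane F9. Enal 10 is oxidised (NaClO2, NaH2PO4, 2-methylbut-2-ene) to dienoic acid F10 and turned into acid chloride F11 with oxalyl chloride. Stille acylation of F9 with F11 (Pd(PPh3)4, toluene, 50 °C; the acyl chloride reacts much faster than the alkenyl bromide) gives dienone F12. Corey–Bakshi–Shibata reduction with (S)-2-methyl-CBS-oxazaborolidine and catecholborane at −78 °C, with the tetrasubstituted alkenyl group as the large substituent, should give the 6R carbinol 22, which lactonises to 23.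

Step 24. The oxidant may attack an olefin face exposed in a minor ring conformer, or the first oxirane may open across the ring, giving diastereomers or bicyclic by-products. The fallback moves the 1,10-epoxidation to the alcohol stage and uses the C8 hydroxyl as a directing group; it sets out from 28 and comes back at 36. VO(acac)2 and tert-butyl hydroperoxide (CH2Cl2, 0 °C) deliver oxygen from the 8α-hydroxyl to the homoallylic C1=C10 olefin and should give 1β,10α-epoxy alcohol F13. Dimethyldioxirane then epoxidises the remaining C4=C5 olefin to diepoxy alcohol F14. Esterification with 31 (N,N'-dicyclohexylcarbodiimide, DMAP) gives ester F15, DDQ gives C13 alcohol F16, Ac2O and pyridine give acetate F17, and buffered HF·pyridine removes the silyl group to give 36.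

**Further compounds**

F1 | step 16 | methyl (3S)-3-[(TBS)oxy]-4,4-dimethoxybutanoate | COC(=O)C[C@H](O[Si](C)(C)C(C)(C)C)C(OC)OC
F2 | step 16 | (3S)-3-[(TBS)oxy]-4,4-dimethoxybutanoic acid | OC(=O)C[C@H](O[Si](C)(C)C(C)(C)C)C(OC)OC
F3 | step 16 | 1,3-dioxoisoindolin-2-yl (3S)-3-[(TBS)oxy]-4,4-dimethoxybutanoate | O=C(C[C@H](O[Si](C)(C)C(C)(C)C)C(OC)OC)ON1C(=O)c2ccccc2C1=O
F4 | step 16 | (2E,6E,9S)-9-[(TBS)oxy]-10,10-dimethoxy-3,7-dimethyldeca-2,6-dien-1-ol | COC(OC)[C@@H](O[Si](C)(C)C(C)(C)C)C/C(C)=C/CC/C(C)=C/CO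
F5 | step 16 | (2S,4E,8E)-2-[(TBS)oxy]-10-hydroxy-4,8-dimethyldeca-4,8-dienal | O=C[C@@H](O[Si](C)(C)C(C)(C)C)C/C(C)=C/CC/C(C)=C/CO
F6 | step 16 | methyl (4S,6E,10E)-4-[(TBS)oxy]-3,12-dihydroxy-2-{[(PMB)oxy]methyl}-6,10-dimethyldodeca-6,10-dienoate, mixture at C2 and C3 | COC(=O)C(COCc1ccc(OC)cc1)C(O)[C@@H](O[Si](C)(C)C(C)(C)C)C/C(C)=C/CC/C(C)=C/CO
F7 | step 16 | methyl (4S,6E,10E)-4-[(TBS)oxy]-2-{[(PMB)oxy]methyl}-6,10-dimethyl-3,12-dioxododeca-6,10-dienoate | COC(=O)C(COCc1ccc(OC)cc1)C(=O)[C@@H](O[Si](C)(C)C(C)(C)C)C/C(C)=C/CC/C(C)=C/C=O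
F8 | step 16 | methyl (2Z,4S,6E,10E)-4-[(TBS)oxy]-2-{[(PMB)oxy]methyl}-6,10-dimethyl-12-oxo-3-{[(trifluoromethyl)sulfonyl]oxy}dodeca-2,6,10-trienoate | COC(=O)/C(COCc1ccc(OC)cc1)=C(\OS(=O)(=O)C(F)(F)F)[C@@H](O[Si](C)(C)C(C)(C)C)C/C(C)=C/CC/C(C)=C/C=O
F9 | step 13 | dimethyl (2Z,4S)-4-[(TBS)oxy]-2-{[(PMB)oxy]methyl}-3-(trimethylstannyl)hex-2-enedioate | COC(=O)/C(COCc1ccc(OC)cc1)=C(\[Sn](C)(C)C)[C@@H](O[Si](C)(C)C(C)(C)C)CC(=O)OC
F10 | step 13 | (2E,6E)-7-bromo-3-methylocta-2,6-dienoic acid | Br/C(C)=C/CC/C(C)=C/C(=O)O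
F11 | step 13 | (2E,6E)-7-bromo-3-methylocta-2,6-dienoyl chloride | Br/C(C)=C/CC/C(C)=C/C(Cl)=O
F12 | step 13 | dimethyl (2Z,4S)-3-[(2E,6E)-7-bromo-3-methylocta-2,6-dienoyl]-4-[(TBS)oxy]-2-{[(PMB)oxy]methyl}hex-2-enedioate | Br/C(C)=C/CC/C(C)=C/C(=O)/C(=C(/COCc1ccc(OC)cc1)C(=O)OC)[C@@H](O[Si](C)(C)C(C)(C)C)CC(=O)OC
F13 | step 24 | (1R,6R,8S,10R)-1,10-epoxy-8-hydroxy-13-[(PMB)oxy]germacra-4E,7(11)-dien-12,6-olide | O[C@H]1C[C@@]2(C)O[C@@H]2CC/C(C)=C/[C@H]2OC(=O)C(COCc3ccc(OC)cc3)=C12
F14 | step 24 | (1R,4R,5R,6S,8S,10R)-1,10:4,5-diepoxy-8-hydroxy-13-[(PMB)oxy]germacr-7(11)-en-12,6-olide | O[C@H]1C[C@@]2(C)O[C@@H]2CC[C@@]2(C)O[C@@H]2[C@H]2OC(=O)C(COCc3ccc(OC)cc3)=C12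
F15 | step 24 | (1R,4R,5R,6S,8S,10R)-1,10:4,5-diepoxy-8-(2-{[(TBS)oxy]methyl}acryloyloxy)-13-[(PMB)oxy]germacr-7(11)-en-12,6-olide | C=C(CO[Si](C)(C)C(C)(C)C)C(=O)O[C@H]1C[C@@]2(C)O[C@@H]2CC[C@@]2(C)O[C@@H]2[C@H]2OC(=O)C(COCc3ccc(OC)cc3)=C12
F16 | step 24 | (1R,4R,5R,6S,8S,10R)-1,10:4,5-diepoxy-13-hydroxy-8-(2-{[(TBS)oxy]methyl}acryloyloxy)germacr-7(11)-en-12,6-olide | C=C(CO[Si](C)(C)C(C)(C)C)C(=O)O[C@H]1C[C@@]2(C)O[C@@H]2CC[C@@]2(C)O[C@@H]2[C@H]2OC(=O)C(CO)=C12
F17 | step 24 | (1R,4R,5R,6S,8S,10R)-13-acetoxy-1,10:4,5-diepoxy-8-(2-{[(TBS)oxy]methyl}acryloyloxy)germacr-7(11)-en-12,6-olide | C=C(CO[Si](C)(C)C(C)(C)C)C(=O)O[C@H]1C[C@@]2(C)O[C@@H]2CC[C@@]2(C)O[C@@H]2[C@H]2OC(=O)C(COC(C)=O)=C12
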